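# Synthesis proposal for CNP0249359.1 by Grob fragmentation of a cis-decalin diol monomesylate

## Analysis of the target

The target is a ten-membered carbocycle numbered C1 (epoxide CH), C2 (CH2), C3 (angelate carbinol), C4 (methyl carbinol), C5 (free secondary carbinol), C6 (CH2), C7 (isopropenyl CH), C8 (angelate carbinol), C9 (acetate carbinol) and C10 (methyl-bearing epoxide carbon). It has eight stereocentres in two runs, C3–C4–C5 and C7–C8–C9–C10–C1. Drawn flat with the numbering counterclockwise, every oxygen and the isopropenyl group lie on the upper (β) face, except the C4 hydroxyl, which is α. The epoxide is cis (C2 and C9 on the same side), so it derives from a Z C1=C10 alkene. The sensitive groups are the two angelates (which isomerise to tiglates when the acyl group is activated by nucleophilic catalysts), the trisubstituted epoxide (open to transannular attack by the C4 and C5 hydroxyls under acid), the vicinal ester and hydroxyl pairs (acyl migration) and the isopropenyl alkene. The difficulty is twofold: a medium ring has to be made, and five oxygen functions of three kinds have to be placed on a mobile ring with control of configuration. The strategy rests on the fact that C5 and C10 face each other across the ring while C5 and C1 both carry oxygen. A C5–C10 bond therefore turns the ring into a decalin (rings A: C10, C1–C5; B: C5–C10) in which O–C5–C10–C1–O is the 1,3-diol monosulfonate pattern of a Grob fragmentation.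

## Retrosynthetic reasoning

**Silyl ethers and acetate (31 ⇐ 30 ⇐ 29).** The two free hydroxyls of 31 are kept as triethylsilyl ethers until the end, so that the last step is a buffered fluoride treatment, with no acid near the epoxide and no base near the esters. The acetate goes onto the only free hydroxyl of 29, which avoids any differentiation of oxygens at that stage.

**Epoxide C–O bonds (29 ⇐ 28).** The epoxide is cut back to the Z alkene of 28. The free C9 allylic hydroxyl must deliver the oxygen to the face it occupies, which also keeps the isopropenyl and angelate alkenes out of the reaction.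

**C9–H bond (28 ⇐ 27).** The C9 carbinol is taken back to the enone carbonyl of 27. The ketone is needed one step earlier as the activating group for C8, and its reduction has to place the new hydroxyl on the β face next to the C8 ester.

**C8–O bond (27 ⇐ 25 + 26, 25 ⇐ 24 ⇐ 23).** The C8 ester is disconnected at the C8–O bond into bromo ketone 25 and cesium angelate 26 (from angelic acid 20). A carboxylate displacement forms the ester without activating the acyl group, so the Z geometry of the angelate is safe, and it inverts C8. That inversion is wanted, because an electrophile is expected to enter the silyl dienol ether 24 on the α face. Compound 24 comes from diol 23 in one silylation that also caps both hydroxyls.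

**C5–H bond and C3 ester (23 ⇐ 22 ⇐ 19 + 20 ⇐ 18).** The C5 carbinol is taken back to the ketone that the fragmentation leaves. The C3 angelate is put on before that reduction, while C3 carries the only secondary hydroxyl (19), so C3 and C5 never need to be told apart.

**Ring-forming bond cleavage (18 ⇐ 16).** Reconnecting C5 to C10 and adding a leaving group at C1 converts the (Z)-enedione 18 into the cis-fused decalin 16. Cutting here, and not at a ring C–C bond to be closed, avoids every medium-ring cyclisation. The forward step must break the ring-fusion bond and give only the Z alkene.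

**C4–O and C5–O bonds (16 ⇐ 15 ⇐ 14 ⇐ 13 ⇐ 12).** The trans-diaxial 4,5-diol is traced to the α-epoxide 13 of the tetrasubstituted alkene 12. Opening at C5 with inversion sets the cis ring fusion and the tertiary C4 carbinol together. The C9 ketone is carried as a silyl ether through this part and unveiled last.

**C1 and C3 oxygens (12 ⇐ 11 ⇐ 10 ⇐ 9 ⇐ 8).** Both come from the cross-conjugated dienone 8: the C1 hydroxyl from the α-epoxide of the less substituted enone double bond by reductive opening, and the C3 hydroxyl by reduction directed from C1. The C1 hydroxyl later also directs the C4–C5 epoxidation.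

**Unsaturation and C9 masking (8 ⇐ 7 ⇐ 6 ⇐ 5 ⇐ 4).** The two ring A double bonds are introduced by dehydrogenation, the first through the silyl enol ether that the cycloaddition delivers. The saturated C9 ketone is reduced and silylated in between, so that no later enolisation, reduction or dehydrogenation can touch ring B.

**C10–C1 and C4–C5 bonds (4 ⇐ 3 + 2, 2 ⇐ 1).** Ring A is cut across these two bonds into (S)-carvone 3 and diene 2 (from 1). The cycloaddition keeps the stereocentre of 3 as C7, turns its carbonyl into C9 and its methyl-bearing carbon into C10, and sets the C10 methyl cis to the isopropenyl group because the diene adds anti to that group.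

## Alternatives that were turned down

**Alternative 1:** The C1=C10 alkene (epoxide precursor) and a C4=C5 alkene (diol precursor) are traced back to the central four-membered ring of the tricycle A1 (rings of six, four and four members). A1 is cut into the cyclohexenone A2 and the silylated methylcyclobutenol A3.

- Forward key step: irradiation joins C10 to C1 and C5 to C4 in an enone–alkene [2+2] cycloaddition. Heating A1 then breaks the C5–C10 and C1–C4 bonds and leaves the ten-membered ring with both double bonds.
- For it: the ring arises in two steps from two small pieces, driven by strain release. C3, C8 and C9 arrive oxygenated, and C8 has its configuration set on a six-membered ring. On the C8 centre and on step count to the macrocycle it is stronger than the chosen route.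
- Against it: the cycloaddition must join two fully substituted carbons (C10 and C4) with the right orientation and face on both partners. The thermal opening runs through a 1,4-diradical, so the alkene geometries follow strain, not the need for Z at C1=C10. The resulting cyclodeca-1,5-diene is also in Cope equilibrium with a divinylcyclohexane. Two trisubstituted ring alkenes would then have to be told apart on a flexible ring, one for epoxidation and one for a dihydroxylation that creates the tertiary C4 carbinol. The isopropenyl group has to be carried as a ketal.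
- Comparison: the chosen route takes the alkene geometry from a stereospecific ground-state step, brings C3 and C4 in as finished carbinols, and leaves only one ring alkene to oxidise.

**Alternative 2:** The C3 and C8 carbonyl groups of the ten-membered dione A4 are joined into a tetrasubstituted C3=C8 double bond shared by two six-membered rings in the bicyclic alkene A5.

- Forward key step: ozone cleaves that double bond.
- For it: no macrocyclisation and no alkene geometry problem. The epoxide, the C9 acetate and the protected 4,5-diol are all set on a rigid bicycle before the ring opens. On control of C9, C10 and C1 this is stronger than the chosen route, which sets them on the ten-membered ring.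
- Against it: ozone attacks the isopropenyl group about as readily as a hindered tetrasubstituted alkene. A4 is a cyclodecane-1,6-dione with a β,γ-epoxy ketone and an α-acetoxy ketone, so transannular aldol reaction, epoxide elimination and epimerisation or acyl shift at C9 all threaten. Both C3 and C8 must afterwards be reduced with the right configuration on the flexible ring and acylated next to other esters. A5 itself, with five stereocentres around a ring-fusion alkene, would be long to make.
- Comparison: the chosen route reduces only one ketone that lacks a neighbouring ester (C5), never exposes the isopropenyl group to an unselective oxidant, and reaches its bicyclic precursor from carvone with the relative configuration fixed by a cycloaddition.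

**Alternative 3:** The C3–C4 bond of diol A6 is cut to give the acyclic keto aldehyde A7.

- Forward key step: SmI2 reduces the C3 aldehyde to a ketyl, which adds to the C4 methyl ketone held in a chelate with the C5 ether. This closes the ten-membered ring as a secondary–tertiary diol.
- For it: C5, C7, C8, C9 and the Z alkene are set in an open chain by acyclic methods. That is stronger than the chosen route for C8 and C9. The free C3 hydroxyl next to a tertiary one is ready for direct angeloylation.
- Against it: the closure of a ten-membered ring pays the full entropic and transannular penalty and competes with intermolecular coupling and simple reduction. A samarium-bridged pinacol transition state places the two oxygens on the same side, whereas A6 needs them on opposite faces of the flat ring. The configuration of the tertiary C4 centre hangs on one chelate. The β,γ-unsaturated aldehyde of A7 is prone to slip into conjugation. The linear sequence to A7 carries four stereocentres and three different protecting groups.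
- Comparison: the chosen route forms the ring by breaking a bond, which has no entropic cost, and fixes C3 and C4 on a chair before the ring exists. It pays for this by setting C8 and C9 on the ring afterwards.

Key step: step 15

## Remarks on the chemistry

- Remark on the chemistry: α and β refer to drawings in which C1 to C10 run counterclockwise, β being the face toward the viewer; in the decalins this is the face of the C10 methyl group.
- Remark on the chemistry: C4 in 4–7 and C9 in 6–15 are drawn as expected (endo adduct; hydride anti to the angular methyl). Neither matters later, since C4 becomes trigonal in 8 and C9 is oxidised in 16.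
- Remark on the chemistry: the silyl dienol ether 24 is drawn with C7 and C10 cis on the C8=C9 bond; the other geometry would converge at 25.

## Steps

Step 1
Reactants: 1 pent-1-en-3-one
Product: 2 (Z)-3-(trimethylsilyloxy)penta-1,3-diene
Conditions: TMSOTf, Et3N, Et2O, 0 °C
Reagents that add atoms: trimethylsilyl trifluoromethanesulfonate, C[Si](C)(C)OS(=O)(=O)C(F)(F)F
Why: Soft enolisation of the ethyl ketone (silyl enol ether formation); only the ethyl side can enolise, and the Z enol ether, which has the methyl group outside the s-cis diene, should predominate.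

Step 2
Reactants: 3 (S)-(+)-carvone; 2 (Z)-3-(trimethylsilyloxy)penta-1,3-diene
Product: 4 cis-fused decalin silyl enol ether (C2=C3 with 3-OTMS; 4α-methyl; 5β-H; 10β-methyl; 7β-isopropenyl; C9 ketone)
Conditions: EtAlCl2 (0.25 equiv), toluene, −20 °C to rt; Et3N quench
Reagents that add atoms: none
Why: Lewis-acid-catalysed Diels–Alder reaction of a 2-methylcyclohexenone with a 2-silyloxydiene; the diene terminus next to the silyloxy carbon bonds to the enone β-carbon (C5) and the CH2 terminus to C10. Suprafacial addition anti to the isopropenyl group gives the cis fusion with the C10 methyl cis to isopropenyl; the endo mode gives the 4α-methyl group.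

Step 3
Reactants: 4 cis-fused decalin silyl enol ether
Product: 5 cis-fused 1-ene-3,9-dione (4α-methyl; 5β-H; 10β-methyl; 7β-isopropenyl)
Conditions: Pd(OAc)2 (10 mol %), O2 (1 atm), DMSO, 40 °C
Reagents that add atoms: none
Why: Saegusa–Ito oxidation; the palladium enolate at C2 can lose only a C1 hydrogen by β-hydride elimination, so the double bond forms regiospecifically at C1=C2, and the C9 ketone is not involved.

Step 4
Reactants: 5 cis-fused 1-ene-3,9-dione
Product: 6 9β-hydroxy-1-en-3-one
Conditions: NaBH4 (0.3 equiv), EtOH, −15 °C
Reagents that add atoms: none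
Why: Chemoselective borohydride reduction; a saturated ketone is reduced faster than a conjugated enone at low temperature in alcohol, as in enediones of the Wieland–Miescher type. Hydride attacks anti to the angular methyl, though the C9 configuration is of no consequence.

Step 5
Reactants: 6 9β-hydroxy-1-en-3-one
Product: 7 9β-triethylsilyl ether of 6
Conditions: TESCl, imidazole, DMF, rt
Reagents that add atoms: chlorotriethylsilane, CC[Si](Cl)(CC)CC
Why: Standard silylation of the only hydroxyl; it masks C9 so that ring B can no longer be enolised, reduced or dehydrogenated during the work on ring A.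

Step 6
Reactants: 7 9β-triethylsilyl ether
Product: 8 cross-conjugated 1,4-dien-3-one (4,10β-dimethyl; 7β-isopropenyl; 9β-OTES)
Conditions: DDQ (1.2 equiv), anhydrous dioxane, 90 °C
Reagents that add atoms: none
Why: Quinone dehydrogenation; the enone can enolise only toward C4, and DDQ abstracts the tertiary C5 hydride from that dienol to give the dienone. Both the C4 and C5 stereocentres are erased, so any C4 epimer of 7 converges here.

Step 7
Reactants: 8 cross-conjugated 1,4-dien-3-one
Product: 9 1α,2α-epoxy-4-en-3-one
Conditions: 30% H2O2, NaOH (cat.), MeOH, 0 °C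
Reagents that add atoms: hydrogen peroxide, OO
Why: Weitz–Scheffer nucleophilic epoxidation; hydroperoxide adds to the unhindered C1 terminus of the disubstituted double bond and not to the fully substituted C5, from the α face opposite the pseudoaxial C10 methyl group, as in 1,4-dien-3-ones of the steroid series.

Step 8
Reactants: 9 1α,2α-epoxy-4-en-3-one
Product: 10 1α-hydroxy-4-en-3-one
Conditions: SmI2 (2.2 equiv), THF/MeOH, −90 °C
Reagents that add atoms: none
Why: Reductive cleavage of the Cα–O bond of an α,β-epoxy ketone by two single-electron transfers; the C1–O bond is untouched, so the 1α configuration is kept, and the β,β-disubstituted enone is not reduced at this temperature.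

Step 9
Reactants: 10 1α-hydroxy-4-en-3-one
Product: 11 4-ene-1α,3β-diol
Conditions: Me4NBH(OAc)3, MeCN/AcOH, −30 °C
Reagents that add atoms: none
Why: Evans–Saksena reduction; the C1 alkoxyborohydride delivers hydride intramolecularly to the α face of C3, which gives the 1,3-anti diol, that is the 3β-alcohol, by 1,2-addition.

Step 10
Reactants: 11 4-ene-1α,3β-diol
Product: 12 3β-TBS ether with free 1α-hydroxyl
Conditions: TBSCl, imidazole, DMF, 0 °C
Reagents that add atoms: tert-butyl(chloro)dimethylsilane, CC(C)(C)[Si](C)(C)Cl
Why: Selective silylation of the allylic, pseudoequatorial C3 hydroxyl; the axial C1 hydroxyl next to the quaternary C10 is much more hindered and stays free for the next two steps.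

Step 11
Reactants: 12 3β-TBS ether
Product: 13 4α,5α-epoxide (1α-OH; 3β-OTBS; 9β-OTES)
Conditions: VO(acac)2 (5 mol %), tBuOOH, CH2Cl2, 0 °C to rt
Reagents that add atoms: tert-butyl hydroperoxide, CC(C)(C)OO
Why: Hydroxyl-directed epoxidation of a cyclohex-3-enol unit; the axial homoallylic C1 vanadate delivers oxygen to the α face of the tetrasubstituted alkene. The C10 methyl and the C3 silyl ether on the β face reinforce this, and the isopropenyl group has no directing hydroxyl and stays intact.

Step 12
Reactants: 13 4α,5α-epoxide
Product: 14 1α-mesylate of 13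
Conditions: MsCl, Et3N, CH2Cl2, −10 °C
Reagents that add atoms: methanesulfonyl chloride, CS(=O)(=O)Cl
Why: Sulfonylation through sulfene reaches even the hindered secondary hydroxyl, which is the only free one; it is done before the diol is released so that no other hydroxyl competes.

Step 13
Reactants: 14 1α-mesylate
Product: 15 cis-fused 4α,5β,9β-triol (1α-OMs; 3β-OTBS; 4β,10β-dimethyl; 7β-isopropenyl)
Conditions: 0.2 M HClO4, THF/H2O (3:1), 0 °C to rt
Reagents that add atoms: water, O
Why: Acid-catalysed anti hydrolysis of the tetrasubstituted epoxide; the C5–O bond should ionise and not C4–O, because positive charge at C4 would sit next to the silyloxy-bearing C3. Water enters C5 from the β face with inversion, giving the cis fusion and the trans-diaxial diol, and the acid also cleaves the triethylsilyl ether while the more stable TBS ether should survive.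

Step 14
Reactants: 15 cis-fused 4α,5β,9β-triol
Product: 16 cis-fused 4α,5β-dihydroxy-9-ketone (1α-OMs; 3β-OTBS; 4β,10β-dimethyl; 7β-isopropenyl)
Conditions: Dess–Martin periodinane, NaHCO3, CH2Cl2, 0 °C to rt
Reagents that add atoms: none
Why: Dess–Martin oxidation of the only secondary alcohol; the two tertiary hydroxyls cannot be oxidised, and the buffered neutral medium spares the mesylate and the β-hydroxy ketone.

Step 15
Reactants: 16 cis-fused 4α,5β-dihydroxy-9-ketone
Product: 18 (Z)-3β-TBSO-4α-hydroxy-4β,10-dimethyl-7β-isopropenylcyclodec-1(10)-ene-5,9-dione, via potassium C5 alkoxide 17 (not isolated)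
Conditions: KOtBu (1.2 equiv), tBuOH/THF, 0 °C
Reagents that add atoms: none
Why: Deprotonation of the tertiary C5 hydroxyl gives alkoxide 17, in which an oxygen lone pair, the C5–C10 bond and the C1–O bond of the equatorial mesylate are antiperiplanar, so the fusion bond breaks and mesylate leaves in one concerted heterolytic step (Grob fragmentation; the closest known type is the Wharton fragmentation of decalin-1,3-diol monosulfonates to cyclodecenones). No ring is closed: the ten-membered ring appears because the bond shared by rings A and B is cleaved. No stereocentre is formed; C5 becomes a ketone and C1=C10 an alkene. The step needs Z geometry and chemoselectivity for fragmentation over retro-aldol opening, oxetane formation and elimination. Geometry is fixed by the cis fusion: in the chair of ring A that keeps the C4 and C10 methyl groups equatorial (the other chair has them syn-axial), C9 is axial and gauche to C2 while the mesylate is equatorial, so C2 and C9 end up cis. In the same chair the mesylate has no antiperiplanar hydrogen, which excludes elimination, and the aligned concerted path should outrun the stepwise retro-aldol route through the C9 enolate. The C3 silyl ether keeps a second alkoxide away from C1, and the C4 alkoxide has no leaving group in a 1,3-relationship.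

Step 16
Reactants: 18 (Z)-cyclodecenedione 3β-TBS ether
Product: 19 (Z)-3β,4α-dihydroxy-4β,10-dimethyl-7β-isopropenylcyclodec-1(10)-ene-5,9-dione
Conditions: HF·pyridine, pyridine, THF, 0 °C to rt
Reagents that add atoms: none
Why: Fluoride cleavage of the silyl ether under buffered, weakly acidic conditions; this avoids the alkoxides that could trigger retro-aldol or acyloin shifts in the hydroxy diketone.

Step 17
Reactants: 19 (Z)-3β,4α-dihydroxy-dione; 20 angelic acid
Product: 22 3β-angelate of 19, via mixed anhydride 21 (not isolated)
Conditions: 2,4,6-trichlorobenzoyl chloride, Et3N, toluene, rt; then 19, 60 °C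
Reagents that add atoms: none
Why: Yamaguchi esterification without a nucleophilic catalyst; the alcohol attacks the less hindered angeloyl carbonyl of 21, and the absence of acylpyridinium or ketene intermediates keeps the Z geometry. Only the secondary C3 hydroxyl reacts, as the tertiary C4 hydroxyl is too hindered.

Step 18
Reactants: 22 3β-angelate
Product: 23 5β-alcohol (3β-OAng; 4α,5β-diol; C9 enone)
Conditions: NaBH4, MeOH/CH2Cl2 (1:1), −78 °C
Reagents that add atoms: none
Why: Borohydride at low temperature reduces the saturated, inductively activated α-hydroxy ketone before the conjugated ketone and leaves the conjugated ester alone. Hydride should come from the ring periphery, anti to the C4–C3 ring bond, with the C4 hydroxyl (smaller than methyl and opposed to the carbonyl dipole) on the side of attack and the methyl near the carbonyl oxygen, which gives the 5β-alcohol.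

Step 19
Reactants: 23 5β-alcohol
Product: 24 4α,5β-bis(triethylsilyloxy) compound with C9 triethylsilyl dienol ether (C8=C9; C7 and C10 cis)
Conditions: TESOTf (4 equiv), Et3N (6 equiv), CH2Cl2, −78 to 0 °C
Reagents that add atoms: triethylsilyl trifluoromethanesulfonate, CC[Si](CC)(CC)OS(=O)(=O)C(F)(F)F
Why: Silylation of both hydroxyls together with soft enolisation of the enone; kinetic deprotonation of the O-silylated ketone occurs at the α′ carbon C8 to give the cross-conjugated dienol ether, and no strong base touches the ester.

Step 20
Reactants: 24 silyl dienol ether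
Product: 25 8α-bromo-9-ketone (3β-OAng; 4α,5β-bis-OTES)
Conditions: NBS, THF, −78 °C
Reagents that add atoms: N-bromosuccinimide, O=C1CCC(=O)N1Br
Why: Bromination of a silyl enol ether at its nucleophilic carbon; the electron-rich enol ether reacts before the isopropenyl and angelate alkenes. With the C7 hydrogen eclipsing the enol ether (allylic strain) and the C7–C6 ring bond on the inner face, bromine should enter from the periphery and end on the α face, the epimer the next step needs.

Step 21
Reactants: 25 8α-bromo-9-ketone; 20 angelic acid
Product: 27 3β,8β-bis(angelate) enone (4α,5β-bis-OTES), via cesium angelate 26 (not isolated)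
Conditions: Cs2CO3, DMF, 0 °C to rt
Reagents that add atoms: none
Why: SN2 displacement of an α-bromo ketone by a carboxylate with inversion at C8, giving the 8β-ester; the carboxyl group is never activated, so the Z geometry is safe, and the ketone has no α′ hydrogen for a Favorskii pathway.

Step 22
Reactants: 27 3β,8β-bis(angelate) enone
Product: 28 9β-allylic alcohol
Conditions: NaBH4, CeCl3·7H2O, MeOH, −78 °C
Reagents that add atoms: none
Why: Luche reduction, selective for 1,2-addition to the enone and inert toward the conjugated esters. Hydride should attack from the periphery, anti to the C8–C7 ring bond and past the small C8 hydrogen, with the cerium-coordinated acyloxy group near the carbonyl oxygen, which gives the 9β-alcohol; the cold, weakly acidic medium suppresses acyl shift from O8 to O9.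

Step 23
Reactants: 28 9β-allylic alcohol
Product: 29 1β,10β-epoxy-9β-alcohol
Conditions: VO(acac)2 (5 mol %), tBuOOH, CH2Cl2, 0 °C
Reagents that add atoms: tert-butyl hydroperoxide, CC(C)(C)OO
Why: Hydroxyl-directed epoxidation of a (Z)-cycloalkenol; the vanadate ester delivers oxygen at a small O–C–C=C dihedral angle, on the face opposite the C9–C8 ring bond, which places the epoxide cis to the hydroxyl, as with medium-ring (Z)-cycloalkenols. The Z alkene gives the cis epoxide, and the isopropenyl and angelate alkenes have no directing group.

Step 24
Reactants: 29 epoxy alcohol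
Product: 30 9β-acetate
Conditions: Ac2O, DMAP (cat.), pyridine, rt
Reagents that add atoms: acetic anhydride, CC(=O)OC(C)=O
Why: Acetylation of the only free hydroxyl; the basic, non-nucleophilic medium leaves the epoxide, the silyl ethers and the angelates unchanged.

Step 25
Reactants: 30 9β-acetate
Product: 31 CNP0249359.1
Conditions: HF·pyridine, pyridine, THF, 0 °C to rt
Reagents that add atoms: none
Why: Buffered fluoride removes the secondary and the tertiary triethylsilyl ether without alkoxide formation, which guards against acyl migration and against transannular opening of the epoxide by the liberated hydroxyls.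

## Compound list

1 | pent-1-en-3-one | C=CC(=O)CC | starting material
2 | (Z)-3-(trimethylsilyloxy)penta-1,3-diene | C=C/C(O[Si](C)(C)C)=C/C | intermediate
3 | (S)-(+)-carvone | C=C(C)[C@H]1CC=C(C)C(=O)C1 | starting material
4 | cis-fused decalin silyl enol ether (C2=C3, 3-OTMS; 4α-methyl; 5β-H; 10β-methyl; 7β-isopropenyl; C9 ketone) | C=C(C)[C@H]1C[C@@H]2[C@H](C)C(O[Si](C)(C)C)=CC[C@]2(C)C(=O)C1 | intermediate
5 | cis-fused 1-ene-3,9-dione (4α-methyl; 5β-H; 10β-methyl; 7β-isopropenyl) | C=C(C)[C@H]1C[C@@H]2[C@H](C)C(=O)C=C[C@]2(C)C(=O)C1 | intermediate
6 | 9β-hydroxy-1-en-3-one | C=C(C)[C@H]1C[C@@H]2[C@H](C)C(=O)C=C[C@]2(C)[C@@H](O)C1 | intermediate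
7 | 9β-triethylsilyl ether of 6 | C=C(C)[C@H]1C[C@@H]2[C@H](C)C(=O)C=C[C@]2(C)[C@@H](O[Si](CC)(CC)CC)C1 | intermediate
8 | cross-conjugated 1,4-dien-3-one (4,10β-dimethyl; 7β-isopropenyl; 9β-OTES) | C=C(C)[C@H]1CC2=C(C)C(=O)C=C[C@]2(C)[C@@H](O[Si](CC)(CC)CC)C1 | intermediate
9 | 1α,2α-epoxy-4-en-3-one | C=C(C)[C@H]1CC2=C(C)C(=O)[C@@H]3O[C@@H]3[C@]2(C)[C@@H](O[Si](CC)(CC)CC)C1 | intermediate
10 | 1α-hydroxy-4-en-3-one | C=C(C)[C@H]1CC2=C(C)C(=O)C[C@H](O)[C@]2(C)[C@@H](O[Si](CC)(CC)CC)C1 | intermediate
11 | 4-ene-1α,3β-diol | C=C(C)[C@H]1CC2=C(C)[C@@H](O)C[C@H](O)[C@]2(C)[C@@H](O[Si](CC)(CC)CC)C1 | intermediate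
12 | 3β-TBS ether with free 1α-hydroxyl | C=C(C)[C@H]1CC2=C(C)[C@@H](O[Si](C)(C)C(C)(C)C)C[C@H](O)[C@]2(C)[C@@H](O[Si](CC)(CC)CC)C1 | intermediate
13 | 4α,5α-epoxide (1α-OH; 3β-OTBS; 9β-OTES) | C=C(C)[C@H]1C[C@]23O[C@]3(C)[C@@H](O[Si](C)(C)C(C)(C)C)C[C@H](O)[C@]2(C)[C@@H](O[Si](CC)(CC)CC)C1 | intermediate
14 | 1α-mesylate of 13 | C=C(C)[C@H]1C[C@]23O[C@]3(C)[C@@H](O[Si](C)(C)C(C)(C)C)C[C@H](OS(C)(=O)=O)[C@]2(C)[C@@H](O[Si](CC)(CC)CC)C1 | intermediate
15 | cis-fused 4α,5β,9β-triol (1α-OMs; 3β-OTBS) | C=C(C)[C@H]1C[C@]2(O)[C@](C)(O)[C@@H](O[Si](C)(C)C(C)(C)C)C[C@H](OS(C)(=O)=O)[C@]2(C)[C@@H](O)C1 | intermediate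
16 | cis-fused 4α,5β-dihydroxy-9-ketone (1α-OMs; 3β-OTBS), fragmentation precursor | C=C(C)[C@H]1C[C@]2(O)[C@](C)(O)[C@@H](O[Si](C)(C)C(C)(C)C)C[C@H](OS(C)(=O)=O)[C@]2(C)C(=O)C1 | intermediate
17 | potassium C5 alkoxide of 16 (not isolated) | C=C(C)[C@H]1C[C@]2([O-])[C@](C)(O)[C@@H](O[Si](C)(C)C(C)(C)C)C[C@H](OS(C)(=O)=O)[C@]2(C)C(=O)C1.[K+] | intermediate
18 | (Z)-3β-TBSO-4α-hydroxy-4β,10-dimethyl-7β-isopropenylcyclodec-1(10)-ene-5,9-dione | C=C(C)[C@H]1CC(=O)[C@](C)(O)[C@@H](O[Si](C)(C)C(C)(C)C)C/C=C(C)\C(=O)C1 | intermediate
19 | (Z)-3β,4α-dihydroxy-4β,10-dimethyl-7β-isopropenylcyclodec-1(10)-ene-5,9-dione | C=C(C)[C@H]1CC(=O)[C@](C)(O)[C@@H](O)C/C=C(C)\C(=O)C1 | intermediate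
20 | angelic acid, (Z)-2-methylbut-2-enoic acid | C/C=C(/C)C(=O)O | starting material
21 | angelic 2,4,6-trichlorobenzoic anhydride (not isolated) | C/C=C(/C)C(=O)OC(=O)c1c(Cl)cc(Cl)cc1Cl | intermediate
22 | 3β-angelate of 19 | C=C(C)[C@H]1CC(=O)[C@](C)(O)[C@@H](OC(=O)/C(C)=C\C)C/C=C(C)\C(=O)C1 | intermediate
23 | 5β-alcohol (3β-OAng; 4α,5β-diol; C9 enone) | C=C(C)[C@H]1C[C@@H](O)[C@](C)(O)[C@@H](OC(=O)/C(C)=C\C)C/C=C(C)\C(=O)C1 | intermediate
24 | 4α,5β-bis(triethylsilyloxy) C9 triethylsilyl dienol ether (C8=C9; C7 and C10 cis) | C1[C@@H](O[Si](CC)(CC)CC)[C@](C)(O[Si](CC)(CC)CC)[C@@H](OC(=O)/C(C)=C\C)C/C=C(C)\C(O[Si](CC)(CC)CC)=C/[C@H]1C(C)=C | intermediate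
25 | 8α-bromo-9-ketone (3β-OAng; 4α,5β-bis-OTES) | C=C(C)[C@H]1C[C@@H](O[Si](CC)(CC)CC)[C@](C)(O[Si](CC)(CC)CC)[C@@H](OC(=O)/C(C)=C\C)C/C=C(C)\C(=O)[C@@H]1Br | intermediate
26 | cesium angelate (not isolated) | C/C=C(/C)C(=O)[O-].[Cs+] | intermediate
27 | 3β,8β-bis(angelate) enone (4α,5β-bis-OTES) | C=C(C)[C@H]1C[C@@H](O[Si](CC)(CC)CC)[C@](C)(O[Si](CC)(CC)CC)[C@@H](OC(=O)/C(C)=C\C)C/C=C(C)\C(=O)[C@H]1OC(=O)/C(C)=C\C | intermediate
28 | 9β-allylic alcohol | C=C(C)[C@H]1C[C@@H](O[Si](CC)(CC)CC)[C@](C)(O[Si](CC)(CC)CC)[C@@H](OC(=O)/C(C)=C\C)C/C=C(C)\[C@@H](O)[C@H]1OC(=O)/C(C)=C\C | intermediate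
29 | 1β,10β-epoxy-9β-alcohol | C=C(C)[C@H]1C[C@@H](O[Si](CC)(CC)CC)[C@](C)(O[Si](CC)(CC)CC)[C@@H](OC(=O)/C(C)=C\C)C[C@H]2O[C@@]2(C)[C@@H](O)[C@H]1OC(=O)/C(C)=C\C | intermediate
30 | 9β-acetate (4α,5β-bis-OTES) | C=C(C)[C@H]1C[C@@H](O[Si](CC)(CC)CC)[C@](C)(O[Si](CC)(CC)CC)[C@@H](OC(=O)/C(C)=C\C)C[C@H]2O[C@@]2(C)[C@@H](OC(C)=O)[C@H]1OC(=O)/C(C)=C\C | intermediate
31 | CNP0249359.1 (1β,10β-epoxide; 3β,8β-bis-angelate; 4α,5β-diol; 9β-acetate; 7β-isopropenyl) | C=C(C)[C@H]1C[C@@H](O)[C@](C)(O)[C@@H](OC(=O)/C(C)=C\C)C[C@H]2O[C@@]2(C)[C@@H](OC(C)=O)[C@H]1OC(=O)/C(C)=C\C | target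

## Step count and least certain steps

Total step count: 25. Longest linear sequence: 25 steps (from 1 through 2 to 31; 24 steps counted from 3).

**Step 15 (key step).** The alkoxide may open the β-hydroxy ketone by retro-aldol cleavage before the mesylate leaves. The mesylate is then lost from the C9 enolate by a stepwise elimination without geometric control, or the enolate recloses to epimeric ketols. Displacement of the mesylate by the C5 oxygen (oxetane) and an acyloin shift of the product under base are further drains. Fallback: fragment before C9 is a ketone, so that no enolate pathway exists. Triol 15 is treated with KOtBu in THF; it should fragment through the same chair to the (Z)-9β-hydroxy-cyclodecenone F1. Oxidation of the allylic alcohol of F1 with MnO2 rejoins the route at 18.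

**Step 13.** Ionisation at C5 may be followed by proton loss from C6 (allylic alcohol), by a 1,2-shift from C10, or by capture on the α face, which would give the trans-fused diol; some TBS cleavage is also possible. Fallback: deliver the C5 oxygen from inside the molecule. From 14, buffered HF·pyridine removes only the triethylsilyl ether to give the 9β-alcohol F2. Boc2O and DMAP convert it into the tert-butyl carbonate F3. BF3·OEt2 then lets the carbonate carbonyl attack C5 from the β face through a six-membered transition state with loss of 2-methylpropene, giving the cyclic 5β,9β-carbonate F4. Ring size fixes the regiochemistry and the mechanism fixes inversion. Methanolysis of F4 (K2CO3, MeOH, 0 °C) rejoins the route at 15.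

**Step 18.** A hydrogen bond from the C4 hydroxyl to the carbonyl could hold the C4–O bond syn to C=O and turn the facial preference toward the 5α-alcohol, and the twisted enone could compete for hydride. Fallback: remove the hydrogen bond by changing the substrate. From 22, TESOTf and 2,6-lutidine cap the tertiary hydroxyl to give the 4α-silyl ether F5. Its reduction (NaBH4, MeOH/CH2Cl2, −78 °C) then follows the Felkin–Anh and dipole model and should give the 5β-alcohol F6. The conditions of step 19 convert F6 into 24.

**Step 20 (with step 21).** The electrophile may enter on the other face if the ring conformation differs from the model. The bromide may also be epimerised by bromide exchange during the displacement. Either would end in the 8α-ester. Fallback: oxygenate C8 directly and esterify with retention. From 24, Rubottom oxidation (dimethyldioxirane, acetone, −78 °C; then PPTS, MeOH) would place oxygen on the face that bromine took and give the 8β-hydroxy ketone F7. Yamaguchi acylation of F7 with mixed anhydride 21 rejoins the route at 27.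

**Step 22.** If the C8–O bond turns away from the carbonyl to oppose its dipole, peripheral attack gives the 9α-alcohol. The intermediate alkoxide may also take the angelate from O8. Fallback: replace substrate control by reagent control. Corey–Bakshi–Shibata reduction of 27 (oxazaborolidine of the appropriate hand, catecholborane, toluene, −78 °C), a reaction for which enones are the classic substrates, leads directly to 28 under neutral conditions.

## Further compounds

F1 | step 15 | (Z)-9β-hydroxy-3β-TBSO-4α-hydroxy-4β,10-dimethyl-7β-isopropenylcyclodec-1(10)-en-5-one | C=C(C)[C@H]1CC(=O)[C@](C)(O)[C@@H](O[Si](C)(C)C(C)(C)C)C/C=C(C)\[C@@H](O)C1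
F2 | step 13 | 9β-alcohol of epoxy mesylate 14 (triethylsilyl group removed) | C=C(C)[C@H]1C[C@]23O[C@]3(C)[C@@H](O[Si](C)(C)C(C)(C)C)C[C@H](OS(C)(=O)=O)[C@]2(C)[C@@H](O)C1
F3 | step 13 | 9β-tert-butyl carbonate of F2 | C=C(C)[C@H]1C[C@]23O[C@]3(C)[C@@H](O[Si](C)(C)C(C)(C)C)C[C@H](OS(C)(=O)=O)[C@]2(C)[C@@H](OC(=O)OC(C)(C)C)C1
F4 | step 13 | cyclic 5β,9β-carbonate with free 4α-hydroxyl (1α-OMs; 3β-OTBS) | C=C(C)[C@H]1C[C@]2(OC(=O)O3)[C@](C)(O)[C@@H](O[Si](C)(C)C(C)(C)C)C[C@H](OS(C)(=O)=O)[C@]2(C)[C@@H]3C1
F5 | step 18 | 4α-triethylsilyl ether of 22 | C=C(C)[C@H]1CC(=O)[C@](C)(O[Si](CC)(CC)CC)[C@@H](OC(=O)/C(C)=C\C)C/C=C(C)\C(=O)C1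
F6 | step 18 | 5β-alcohol of F5 | C=C(C)[C@H]1C[C@@H](O)[C@](C)(O[Si](CC)(CC)CC)[C@@H](OC(=O)/C(C)=C\C)C/C=C(C)\C(=O)C1
F7 | step 20 | 8β-hydroxy-9-ketone (3β-OAng; 4α,5β-bis-OTES) | C=C(C)[C@H]1C[C@@H](O[Si](CC)(CC)CC)[C@](C)(O[Si](CC)(CC)CC)[C@@H](OC(=O)/C(C)=C\C)C/C=C(C)\C(=O)[C@H]1O
F0 | step 22 | none | none
A1 | alternative 1 | cis-anti-cis tricyclic photoadduct (six-, four- and four-membered rings; new bonds C1–C10 and C4–C5) | CC1(OCCO1)[C@H]2C[C@@H]3[C@@]4(C)[C@@H](O[Si](C)(C)C(C)(C)C)C[C@H]4[C@]3(C)C(=O)[C@H]2O[Si](C)(C)C(C)(C)C
A2 | alternative 1 | 6-(TBS-oxy)-2-methyl-5-(2-methyl-1,3-dioxolan-2-yl)cyclohex-2-enone | CC1(OCCO1)[C@H]2CC=C(C)C(=O)[C@H]2O[Si](C)(C)C(C)(C)C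
A3 | alternative 1 | TBS ether of 2-methylcyclobut-2-enol | CC1=CC[C@@H]1O[Si](C)(C)C(C)(C)C
A4 | alternative 2 | ten-membered 3,8-dione with epoxide, C9 acetate and silylated 4,5-diol | C=C(C)[C@H]1C[C@@H](O[Si](CC)(CC)CC)[C@](C)(O[Si](CC)(CC)CC)C(=O)C[C@H]2O[C@@]2(C)[C@@H](OC(C)=O)C1=O
A5 | alternative 2 | bicyclic alkene with tetrasubstituted C3=C8 double bond shared by two six-membered rings | C=C(C)[C@H]1C[C@@H](O[Si](CC)(CC)CC)[C@](C)(O[Si](CC)(CC)CC)C3C[C@H]2O[C@@]2(C)[C@@H](OC(C)=O)C1=3
A6 | alternative 3 | ten-membered ring with free C3 and C4 hydroxyls (5-OPMB; 9-OTES; 8-OTBS) | C=C(C)[C@H]1C[C@@H](OCc2ccc(OC)cc2)[C@](C)(O)[C@@H](O)C/C=C(C)\[C@@H](O[Si](CC)(CC)CC)[C@H]1O[Si](C)(C)C(C)(C)C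
A7 | alternative 3 | acyclic keto aldehyde (C3 aldehyde; C4 methyl ketone; Z alkene) | O=CC/C=C(C)\[C@@H](O[Si](CC)(CC)CC)[C@@H](O[Si](C)(C)C(C)(C)C)[C@@H](C(C)=C)C[C@@H](OCc1ccc(OC)cc1)C(C)=O
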